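**Retros­ynthetic overview**
- The target comes from a protected 3,8''-biflavanone by acetate methanolysis and hydrogenolysis; the C4 ketone of unit 1 (the catechol flavanone) comes from a 4-methoxyflavan by solvolysis and oxidation.
- The strategy rests on ring C of unit 1: O1 and C4 sit on neighbouring carbons (C8a, C4a) of ring A, and C2 (catechol ring B) and C3 (bonded to C8 of unit 2) carry trans aryl groups. Cutting O1–C2 and C3–C4 gives a methoxy ortho-quinone methide (from 2-hydroxy-4,6-bis(benzyloxy)benzaldehyde and HC(OMe)3) and an (E)-stilbene.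
- The stilbene comes from a Heck coupling of (2S)-8-iodonaringenin triacetate with 3,4-bis(benzyloxy)styrene. The iodide is made from (2S)-naringenin through its tribenzyl ether, because ring A must be an ether to be iodinated at C8 and an ester to steer the cycloaddition; the triacetate itself is too deactivated to iodinate.
- Ring order: all rings of unit 2 come with naringenin, rings A and B of unit 1 with the two benzaldehydes; ring C of unit 1 is the only ring made, in the key step.

Key step: step 8

Remark: commercial (2S)-naringenin of high enantiomeric purity is assumed (checked by chiral HPLC before use). The C3 descriptor of unit 1 is R while C4 is sp3 (14, 15) and S once C4 is a carbonyl (16–18), with no change in space.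

**Step 1**
Reactants: 1 (2S)-naringenin
Product: 2 (2S)-5,7-bis(benzyloxy)-2-[4-(benzyloxy)phenyl]chroman-4-one
Conditions: BnOH (4 equiv), PPh3 (4 equiv), DIAD (4 equiv), THF, 0 °C to rt, then 40 °C
Reagents that add atoms: benzyl alcohol, OCc1ccccc1
Why: Mitsunobu etherification should alkylate all three phenols (the chelated 5-OH included) without carbonate or hydroxide base, so the C2 centre, which epimerises through base-induced ring opening, should stay intact.

**Step 2**
Reactants: 2 (2S)-5,7-bis(benzyloxy)-2-[4-(benzyloxy)phenyl]chroman-4-one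
Product: 3 (2S)-5,7-bis(benzyloxy)-2-[4-(benzyloxy)phenyl]-8-iodochroman-4-one
Conditions: NIS (1.05 equiv), TFA (10 mol %), MeCN, 0 °C to rt, dark
Reagents that add atoms: N-iodosuccinimide, O=C1CCC(=O)N1I
Why: Electrophilic aromatic iodination of ring A; with both 5-O and 7-O alkylated the iodine is expected at C8 (between O1 and the 7-benzyloxy group) and not at C6 (between two benzyloxy groups), the known preference of 5,7-dialkoxyflavonoids, and ring B is far less activated.

**Step 3**
Reactants: 3 (2S)-5,7-bis(benzyloxy)-2-[4-(benzyloxy)phenyl]-8-iodochroman-4-one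
Product: 4 (2S)-5,7-dihydroxy-2-(4-hydroxyphenyl)-8-iodochroman-4-one
Conditions: BCl3 (6 equiv), pentamethylbenzene (9 equiv), CH2Cl2, −78 °C; MeOH then H2O quench
Reagents that add atoms: none
Why: Lewis acid debenzylation with a non-basic cation scavenger should cleave the three aryl benzyl ethers at low temperature and leave the aryl iodide (which hydrogenolysis would remove) and the flavanone untouched.

**Step 4**
Reactants: 4 (2S)-5,7-dihydroxy-2-(4-hydroxyphenyl)-8-iodochroman-4-one
Product: 5 (2S)-5,7-diacetoxy-2-(4-acetoxyphenyl)-8-iodochroman-4-one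
Conditions: Ac2O (6 equiv), pyridine, rt
Reagents that add atoms: acetic anhydride, CC(=O)OC(C)=O
Why: Standard O-acetylation with a weak base; the acetates make ring A of unit 2 electron-poor for the key step and mask the 4'-phenol, whose phenoxide would open ring C.

**Step 5**
Reactants: 6 3,4-bis(benzyloxy)benzaldehyde
Product: 7 3,4-bis(benzyloxy)styrene
Conditions: Ph3PCH3Br (1.3 equiv), KOt-Bu (1.25 equiv), THF, 0 °C to rt
Reagents that add atoms: methyltriphenylphosphonium bromide, C[P+](c1ccccc1)(c1ccccc1)c1ccccc1.[Br-]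
Why: Wittig methylenation of an aromatic aldehyde with a non-stabilised ylide.

**Step 6**
Reactants: 5 (2S)-5,7-diacetoxy-2-(4-acetoxyphenyl)-8-iodochroman-4-one; 7 3,4-bis(benzyloxy)styrene
Product: 8 (2S)-5,7-diacetoxy-2-(4-acetoxyphenyl)-8-[(E)-2-[3,4-bis(benzyloxy)phenyl]ethenyl]chroman-4-one
Conditions: 7 (1.5 equiv), Pd(OAc)2 (5 mol %), Bu4NCl (1 equiv), NaHCO3 (2.5 equiv), DMF, 60 °C, dark
Reagents that add atoms: none
Why: Heck reaction under ligand-free phase-transfer conditions: oxidative addition of the aryl iodide, syn insertion at the terminal carbon of the styrene and syn β-hydride elimination should give the (E)-stilbene, and solid NaHCO3 is mild enough for the acetates and the C2 centre.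

**Step 7**
Reactants: 9 2,4,6-trihydroxybenzaldehyde
Product: 10 2-hydroxy-4,6-bis(benzyloxy)benzaldehyde
Conditions: BnBr (2.1 equiv), K2CO3 (2.2 equiv), DMF, 0 °C to rt
Reagents that add atoms: benzyl bromide, BrCc1ccccc1
Why: Williamson etherification; the 4-OH and one ortho-OH are alkylated while the remaining ortho-OH, hydrogen-bonded to the formyl group, should stay free.

**Step 8**
Reactants: 8 (2S)-5,7-diacetoxy-2-(4-acetoxyphenyl)-8-[(E)-2-[3,4-bis(benzyloxy)phenyl]ethenyl]chroman-4-one; 10 2-hydroxy-4,6-bis(benzyloxy)benzaldehyde; 11 trimethyl orthoformate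
Product: 14 (2S)-5,7-diacetoxy-2-(4-acetoxyphenyl)-8-[(2R,3R)-5,7-bis(benzyloxy)-2-[3,4-bis(benzyloxy)phenyl]-4-methoxychroman-3-yl]chroman-4-one (2,3-trans; C4 epimers), via 2-(dimethoxymethyl)-3,5-bis(benzyloxy)phenol 12 (not isolated), via methoxy ortho-quinone methide 13 (not isolated)
Conditions: 10 (1.5 equiv) and 11 (2 equiv) premixed with a confined BINOL-derived imidodiphosphorimidate Brønsted acid (N-triflyl, 3,3'-aryl = 3,5-(CF3)2C6H3; 10 mol %; antipode chosen by a small screen), 4 Å MS, CH2Cl2, −40 °C; then 8, −40 to 0 °C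
Reagents that add atoms: none
Why: Proposed new method: the acid turns 10 and 11 into acetal 12 and ionises it to the methoxy ortho-quinone methide 13 (reacting as its O-protonated benzylic oxocarbenium ion paired with the chiral anion); the stilbene carbon bearing unit 2 attacks the oxocarbenium carbon (C3–C4) and the phenol oxygen then collapses onto the benzylic cation next to ring B (O1–C2), an asynchronous inverse-demand hetero-[4+2]. The closest known reaction type is the acid-promoted three-component union of salicylaldehydes, orthoformates and styrenes to 4-alkoxy-2-arylchromans, together with ion-pair control of oxocarbenium cycloadditions by confined chiral acids; a 1,2-diaryl alkene under such control is the extension. Ring C of unit 1 closes as a six-membered ring by attack of the phenol oxygen on the cationic carbon (6-endo-type closure, the second bond of the [4+2]). C3 is set in the C–C bond formation, where the chiral anion selects the alkene face, and C2 follows from C3 because the (E)-geometry and a diequatorial closure give the 2,3-trans pair; since unit 2 is already homochiral the two possible trans adducts are diastereomers and the minor one should be removable by chromatography, while C4 is uncontrolled and erased later. The step needs regioselectivity (carbon to the unit 2 end, oxygen to the ring B end): the para-benzyloxy group of ring B stabilises the cation, whereas ring A of unit 2 is deactivated by two acetoxy groups and the C4 carbonyl and is twisted by its two ortho substituents.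

**Step 9**
Reactants: 14 the 4-methoxyflavan cycloadduct
Product: 15 (2S)-5,7-diacetoxy-2-(4-acetoxyphenyl)-8-[(2R,3R)-5,7-bis(benzyloxy)-2-[3,4-bis(benzyloxy)phenyl]-4-hydroxychroman-3-yl]chroman-4-one (C4 epimers)
Conditions: TsOH·H2O (0.2 equiv), THF/H2O (4:1), 0.01 M, 0 °C to rt
Reagents that add atoms: water, O
Why: SN1 solvolysis: the C4–OMe bond should ionise under mild acid to a benzylic cation stabilised by O1 and the 5- and 7-benzyloxy groups, and water in large excess captures it, as in the solvolysis of leucoanthocyanidin-type 4-substituted flavans; the C4 configuration does not matter.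

**Step 10**
Reactants: 15 the flavan-4-ol
Product: 16 (2S)-5,7-diacetoxy-2-(4-acetoxyphenyl)-8-[(2R,3S)-5,7-bis(benzyloxy)-2-[3,4-bis(benzyloxy)phenyl]-4-oxochroman-3-yl]chroman-4-one
Conditions: Dess–Martin periodinane (1.5 equiv), pyridine (5 equiv), CH2Cl2, 0 °C to rt
Reagents that add atoms: none
Why: Dess–Martin oxidation of the secondary benzylic alcohol to the flavanone ketone under buffered conditions that should not epimerise either C2 centre.

**Step 11**
Reactants: 16 the protected biflavanone
Product: 17 (2S)-8-[(2R,3S)-5,7-bis(benzyloxy)-2-[3,4-bis(benzyloxy)phenyl]-4-oxochroman-3-yl]-5,7-dihydroxy-2-(4-hydroxyphenyl)chroman-4-one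
Conditions: HCl (1.25 M in MeOH), THF, rt to 40 °C
Reagents that add atoms: none
Why: Acid-catalysed methanolysis of the three aryl acetates avoids phenoxide formation, so neither C2 centre can open, and acid enolisation of the unit 1 ketone lets C3 settle in the more stable 2,3-trans (diequatorial) arrangement.

**Step 12**
Reactants: 17 the tetra-O-benzyl biflavanone
Product: 18 (2S)-8-[(2R,3S)-2-(3,4-dihydroxyphenyl)-5,7-dihydroxy-4-oxochroman-3-yl]-5,7-dihydroxy-2-(4-hydroxyphenyl)chroman-4-one (target)
Conditions: H2 (1 atm), 10% Pd/C, THF/MeOH (1:1), rt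
Reagents that add atoms: none
Why: Hydrogenolysis of the four aryl benzyl ethers over palladium; the chelated aryl ketones and the ring C–O bonds of flavanones normally survive these mild conditions.

**Compound list**
1 | (2S)-naringenin | O=C1C[C@@H](c2ccc(O)cc2)Oc2c1c(O)cc(O)c2 | starting material
2 | (2S)-5,7-bis(benzyloxy)-2-[4-(benzyloxy)phenyl]chroman-4-one | O=C1C[C@@H](c2ccc(OCc3ccccc3)cc2)Oc2c1c(OCc1ccccc1)cc(OCc1ccccc1)c2 | intermediate
3 | (2S)-5,7-bis(benzyloxy)-2-[4-(benzyloxy)phenyl]-8-iodochroman-4-one | O=C1C[C@@H](c2ccc(OCc3ccccc3)cc2)Oc2c1c(OCc1ccccc1)cc(OCc1ccccc1)c2I | intermediate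
4 | (2S)-5,7-dihydroxy-2-(4-hydroxyphenyl)-8-iodochroman-4-one | O=C1C[C@@H](c2ccc(O)cc2)Oc2c1c(O)cc(O)c2I | intermediate
5 | (2S)-5,7-diacetoxy-2-(4-acetoxyphenyl)-8-iodochroman-4-one | O=C1C[C@@H](c2ccc(OC(C)=O)cc2)Oc2c1c(OC(C)=O)cc(OC(C)=O)c2I | intermediate
6 | 3,4-bis(benzyloxy)benzaldehyde | O=Cc1ccc(OCc2ccccc2)c(OCc2ccccc2)c1 | starting material
7 | 3,4-bis(benzyloxy)styrene | C=Cc1ccc(OCc2ccccc2)c(OCc2ccccc2)c1 | intermediate
8 | (2S)-5,7-diacetoxy-2-(4-acetoxyphenyl)-8-[(E)-2-[3,4-bis(benzyloxy)phenyl]ethenyl]chroman-4-one | O=C1C[C@@H](c2ccc(OC(C)=O)cc2)Oc2c1c(OC(C)=O)cc(OC(C)=O)c2/C=C/c1ccc(OCc2ccccc2)c(OCc2ccccc2)c1 | intermediate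
9 | 2,4,6-trihydroxybenzaldehyde | O=Cc1c(O)cc(O)cc1O | starting material
10 | 2-hydroxy-4,6-bis(benzyloxy)benzaldehyde | O=Cc1c(O)cc(OCc2ccccc2)cc1OCc1ccccc1 | intermediate
11 | trimethyl orthoformate | COC(OC)OC | starting material
12 | 2-(dimethoxymethyl)-3,5-bis(benzyloxy)phenol (not isolated) | COC(OC)c1c(O)cc(OCc2ccccc2)cc1OCc1ccccc1 | intermediate
13 | 3,5-bis(benzyloxy)-6-(methoxymethylene)cyclohexa-2,4-dienone, the methoxy ortho-quinone methide (not isolated) | COC=C1C(=O)C=C(OCc2ccccc2)C=C1OCc1ccccc1 | intermediate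
14 | (2S)-5,7-diacetoxy-2-(4-acetoxyphenyl)-8-[(2R,3R)-5,7-bis(benzyloxy)-2-[3,4-bis(benzyloxy)phenyl]-4-methoxychroman-3-yl]chroman-4-one, 2,3-trans, C4 epimers | O=C1C[C@@H](c2ccc(OC(C)=O)cc2)Oc2c1c(OC(C)=O)cc(OC(C)=O)c2[C@@H]1C(OC)c2c(OCc3ccccc3)cc(OCc3ccccc3)cc2O[C@H]1c1ccc(OCc2ccccc2)c(OCc2ccccc2)c1 | intermediate
15 | (2S)-5,7-diacetoxy-2-(4-acetoxyphenyl)-8-[(2R,3R)-5,7-bis(benzyloxy)-2-[3,4-bis(benzyloxy)phenyl]-4-hydroxychroman-3-yl]chroman-4-one, C4 epimers | O=C1C[C@@H](c2ccc(OC(C)=O)cc2)Oc2c1c(OC(C)=O)cc(OC(C)=O)c2[C@@H]1C(O)c2c(OCc3ccccc3)cc(OCc3ccccc3)cc2O[C@H]1c1ccc(OCc2ccccc2)c(OCc2ccccc2)c1 | intermediate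
16 | (2S)-5,7-diacetoxy-2-(4-acetoxyphenyl)-8-[(2R,3S)-5,7-bis(benzyloxy)-2-[3,4-bis(benzyloxy)phenyl]-4-oxochroman-3-yl]chroman-4-one | O=C1C[C@@H](c2ccc(OC(C)=O)cc2)Oc2c1c(OC(C)=O)cc(OC(C)=O)c2[C@@H]1C(=O)c2c(OCc3ccccc3)cc(OCc3ccccc3)cc2O[C@H]1c1ccc(OCc2ccccc2)c(OCc2ccccc2)c1 | intermediate
17 | (2S)-8-[(2R,3S)-5,7-bis(benzyloxy)-2-[3,4-bis(benzyloxy)phenyl]-4-oxochroman-3-yl]-5,7-dihydroxy-2-(4-hydroxyphenyl)chroman-4-one | O=C1C[C@@H](c2ccc(O)cc2)Oc2c1c(O)cc(O)c2[C@@H]1C(=O)c2c(OCc3ccccc3)cc(OCc3ccccc3)cc2O[C@H]1c1ccc(OCc2ccccc2)c(OCc2ccccc2)c1 | intermediate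
18 | (2S)-8-[(2R,3S)-2-(3,4-dihydroxyphenyl)-5,7-dihydroxy-4-oxochroman-3-yl]-5,7-dihydroxy-2-(4-hydroxyphenyl)chroman-4-one | O=C1C[C@@H](c2ccc(O)cc2)Oc2c1c(O)cc(O)c2[C@@H]1C(=O)c2c(O)cc(O)cc2O[C@H]1c1ccc(O)c(O)c1 | target

**Step count**
Total: 12 steps. Longest linear sequence: 10 steps (1, 2, 3, 4, 6, 8, 9, 10, 11, 12).

**Steps most likely to fail**

Step 8 (proposed new method). The C3–C4 bond joins two carbons that each carry a doubly ortho-substituted aryl group, so the cycloaddition may be too slow. The alkene may also add with reversed orientation, the catalyst may discriminate the alkene faces poorly, or the acid may re-ionise the product at C4 and lead to self-condensation. The fallback uses a smaller, methoxy-free ortho-quinone methide and known chemistry; it sets out from 10 and 8 and comes back at 15. NaBH4 in MeOH/THF reduces 10 to the salicyl alcohol 2-(hydroxymethyl)-3,5-bis(benzyloxy)phenol F1, which is used fresh. An achiral acid (diphenyl phosphate, CH2Cl2, 0 °C) or heating in toluene dehydrates F1 to the parent ortho-quinone methide, which should add to 8 in the known [4+2] manner of ortho-hydroxybenzyl alcohols with aryl alkenes. This gives the 4-unsubstituted 2,3-trans flavan (2S)-5,7-diacetoxy-2-(4-acetoxyphenyl)-8-[(2R,3S)-5,7-bis(benzyloxy)-2-[3,4-bis(benzyloxy)phenyl]chroman-3-yl]chroman-4-one F2. Because unit 2 is homochiral, F2 and its (2S,3R) isomer are diastereomers and are separated by chromatography. Benzylic oxidation of F2 at C4 with DDQ in wet CH2Cl2, the standard C4 functionalisation of 5,7-dialkoxyflavans, should then give alcohol 15.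

Step 9. The C4 cation may lose the C3 proton to give the flav-3-ene, or may alkylate the electron-rich ring A of a second molecule, instead of being captured by water. The fallback replaces solvolysis by oxidation; it sets out from 14 and comes back at 16. DDQ (2.5 equiv) in wet, buffered CH2Cl2 should abstract hydride from C4–H of the benzylic methyl ether, and water converts the resulting methoxy-stabilised cation into ketone 16 through its hemiketal. The hydroquinone formed is acidic enough to epimerise C4, so both epimers can reach the conformer with an axial C4–H, and any 4-ol formed on the way is oxidised by DDQ as well.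

Step 6. Insertion at the doubly ortho-substituted arylpalladium centre may be slow, and prolonged heating with base may open ring C of unit 2 (loss of configuration at C2) or cleave acetates. The fallback is a base-free Stille coupling; it sets out from 6 and 5 and comes back at 8. Ohira–Bestmann homologation of 6 (dimethyl (1-diazo-2-oxopropyl)phosphonate, K2CO3, MeOH) gives 4-ethynyl-1,2-bis(benzyloxy)benzene F3. Radical hydrostannation (Bu3SnH, AIBN, toluene, 90 °C, equilibrating conditions) should give (E)-tributyl[2-[3,4-bis(benzyloxy)phenyl]ethenyl]stannane F4. Coupling of F4 with 5 (Pd2(dba)3, AsPh3, CuI, DMF, 50 °C) should deliver stilbene 8 under neutral conditions.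

**Further compounds**
F1 | step 8 | 2-(hydroxymethyl)-3,5-bis(benzyloxy)phenol | OCc1c(O)cc(OCc2ccccc2)cc1OCc1ccccc1
F2 | step 8 | (2S)-5,7-diacetoxy-2-(4-acetoxyphenyl)-8-[(2R,3S)-5,7-bis(benzyloxy)-2-[3,4-bis(benzyloxy)phenyl]chroman-3-yl]chroman-4-one | O=C1C[C@@H](c2ccc(OC(C)=O)cc2)Oc2c1c(OC(C)=O)cc(OC(C)=O)c2[C@@H]1Cc2c(OCc3ccccc3)cc(OCc3ccccc3)cc2O[C@H]1c1ccc(OCc2ccccc2)c(OCc2ccccc2)c1
F0 | step 9 | none | none
F3 | step 6 | 4-ethynyl-1,2-bis(benzyloxy)benzene | C#Cc1ccc(OCc2ccccc2)c(OCc2ccccc2)c1
F4 | step 6 | (E)-tributyl[2-[3,4-bis(benzyloxy)phenyl]ethenyl]stannane | CCCC[Sn](CCCC)(CCCC)/C=C/c1ccc(OCc2ccccc2)c(OCc2ccccc2)c1
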